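The north charge holds 1.00 M of substrate and 3.00 M of partner against 0.00500 M of catalyst, so catalyst is far less than either, yet it starts the reaction.

| setting | north | south-east | north-west | north-east | south-west |
|---|---|---|---|---|---|
| substrate | 1.00 M | 1.00 M | 1.00 M | 3.00 M | 0.300 M |
| partner | 3.00 M | 1.50 M | 3.00 M | 3.00 M | 2.30 M |
| catalyst | 0.00500 M | 0.00500 M | 0.00250 M | 0.00500 M | 0.00500 M |
| time |  |  |  |  | 170 s |

| run | time / s | [target] / M |
|---|---|---|
| north run | 24 | 0.007 |
| north run | 49 | 0.026 |
| north run | 73 | 0.062 |
| north run | 97 | 0.139 |
| north run | 120 | 0.277 |
| north run | 150 | 0.522 |
| north run | 170 | 0.657 |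
| south-east run | 24 | 0.008 |
| south-east run | 49 | 0.016 |
| south-east run | 73 | 0.036 |
| south-east run | 97 | 0.060 |
| south-east run | 120 | 0.096 |
| south-east run | 150 | 0.164 |
| south-east run | 170 | 0.218 |
| north-west run | 24 | 0 |
| north-west run | 49 | 0.012 |
| north-west run | 73 | 0.015 |
| north-west run | 97 | 0.041 |
| north-west run | 120 | 0.090 |
| north-west run | 150 | 0.240 |
| north-west run | 170 | 0.388 |
| north-east run | 24 | 0.048 |
| north-east run | 49 | 0.694 |
| north-east run | 73 | 1.797 |
| north-east run | 97 | 2.293 |
| north-east run | 120 | 2.482 |
| north-east run | 150 | 2.573 |
| north-east run | 170 | 2.605 |

(standard deviation of a reading: 0.005 M)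

- Overall: substrate + partner -> target, with catalyst as catalyst.
- Constant volume, constant temperature.
- A reading of a species includes what of it is bound.
- An order is taken over about fifteen percent of the charge, up and down.

1. reaction order in [substrate] at the outset, round the charge of the north run, defined at two percent of the substrate turned into target (one fixed amount of target, the same in the runs compared)
2. reaction order in [catalyst] at the outset, round the charge of the north run, defined at two percent of the substrate turned into target
3. target in the south-west run at 170 s, as a share of the substrate charged

I worked in logarithms. In the north run, log target climbs nearly straight from 49 s to 97 s, so target feeds its own formation (autocatalysis) with a growth constant of 0.0349 s⁻¹. I took this as proportional to substrate times partner, which gave 0.0116 M⁻² s⁻¹. For a steady catalysed rate plus this growth: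

target at time t = hand-over amount × (e^(growth constant × t) − 1)

The north reading at 49 s gave 0.00573 M for the hand-over amount, the amount of target at which the self-feeding path makes as much as the catalysed path. I assumed that the catalysed rate scales with substrate and ignores partner, so substrate cancels and the hand-over amount scales inversely with partner. The south-east run tested this: its growth constant of 0.0175 s⁻¹ and hand-over amount of 0.0115 M gave 0.212 M at 170 s, against a reading of 0.218 M.

The catalysed share of the rate at any amount of target follows:

share = hand-over amount / (hand-over amount + target)

At 2 percent conversion in the north run, target is 0.0200 M, so the share is 22.3 %. The north-west run lies below the north run at 97 s by a ratio that gives an order of 1.76 for the catalysed path. Multiplying by the share, I expected an order in catalyst of 0.392. The north-east growth constant of 0.107 s⁻¹ gave an order in substrate of 1.02 for the self-feeding path. I had assumed that the catalysed rate scales with substrate too, so I took this as my order for the whole rate.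

For the south-west run, the growth constant is 0.00803 s⁻¹ and the hand-over amount is 0.00748 M. The curve starts with a slope of 6.01 × 10⁻⁵ M s⁻¹ and crosses the hand-over amount at 86.3 s, before the asked time. It reaches 0.0218 M at 170 s, still climbing and far below the substrate charge, so I expected 7.27 % of that charge as target.

The forecast, which said “so target is autocatalytic”, gave 0.95 for substrate, 0.42 for catalyst and 8.3 % for the south-west run. The simulation gave 1.0, 0.32 and 6.85 %.

    catalyst + substrate ⇌ catalyst-substrate complex, settled at all times (0.2440 M⁻¹)
    catalyst + partner ⇌ catalyst-reagent complex, settled at all times (3.050 M⁻¹)
    catalyst-substrate complex + catalyst-reagent complex → target + 2 catalyst (286.0 M⁻¹ s⁻¹)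
    target → decomposed product (5.810 × 10⁻⁴ s⁻¹)
    substrate + partner + target → 2 target (0.01340 M⁻² s⁻¹)

In the south-west run, 6.85 % of the charge is 0.0205 M of target, 2.74 times my hand-over amount, which on my reckoning puts the catalysed share of the rate at 26.7 % at 170 s. Round the north charge the two paths show in the order in catalyst: with the self-feeding step removed, that order is 2.2 instead of 0.32. Their ratio puts the catalysed share of the rate in the north run at 2 percent conversion at 14.7 %.

(The runs are calculated for substances that don't exist; the scatter is artificial.)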